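## Analysis of the target

The target (41) is a briarane: a cyclohexene ring A (C1, C10–C14) is trans-fused through C1–C10 to a ten-membered ring (C1–C10), and a γ-lactone (O7–C19–C17–C8) spans C7–C8. It has eleven stereocentres (C1, C2, C3, C4, C7, C8, C9, C10, C11, C12, C17) and a Z C5=C6 olefin. The C15 methyl on quaternary C1 and H-10 are trans; O2 and O3 are cis and O3/O4 trans; O7 and the C8 hydroxyl share one face with C17 on the other; the C8 and C17 hydroxyls are trans on the lactone; the C11/C12 diol is cis and anti to C15. The sensitive groups are three secondary acetates (C2, C4, C9) next to free hydroxyls at C3 and C12 (acyl migration under base), a tertiary β-hydroxy lactone (retro-aldol), an allylic acetate at C4 and an allylic alcohol at C12. The synthesis is hard because a medium ring must be made while the contiguous array C7–C8–C9–C10–C1, with two fully substituted carbons, is set, and because five secondary oxygens must end up differentiated. The strategy rests on C5=C6 and the C9–C10 bond lying 1,5 to each other across C7–C8. If C9–C10 is taken back to an olefin conjugated with a C11 ketone, the cyclodeca-1,5-diene is what a cyclobutane spanning C5–C10 and C6–C9 releases on opening, that is a bicyclo[2.2.0]hexane fused to a decalin made of ring A and a six-membered ring B (C1–C5, C10).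

## Retrosynthetic reasoning

41 to 40. The C11–O and C12–O bonds are cut last. Both oxygens sit on the α face of ring A, anti to C15, so they can come from cis-dihydroxylation of the C11=C12 olefin of the 1-methylcyclohexa-1,3-diene in 40. This avoids any protecting group on the diol; the forward step must pick the trisubstituted olefin of the diene and leave three acetates untouched.

40 to 37. The C4–O acetate bond is cut. A free C3 hydroxyl trans to a C4 acetate is what an SN2 opening of a 3,4-epoxide at its allylic carbon gives, so 40 comes from diacetate epoxide 39, epoxy diol 38 and dienol 37. The C2 hydroxyl of 37 directs the epoxidation to its own face. The 2-OAc/3-OH/4-OAc pattern then arises with no protecting group at C3.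

37 to 30 and 32. In the lactone, O7–C19 and C8–C17 are cut. C17–C19 with its tertiary hydroxyl and methyl is a lactic acid unit, brought in as dioxolanone 32 (from (R)-lactic acid 31) through enolate 33, which adds to C8 ketone 30 to give 34. The C7 hydroxyl then closes the lactone (35, 36). C9 stays silylated so that only O7 can lactonise.

30 to 27. The C8 ketone comes from the 7,8-diol 28, freed from acetonide 27 and differentiated by silylating the less hindered allylic C7 hydroxyl (29).

27 to 23. The C3=C4 olefin and the C2 carbinol come from C2 ketone 23 by dehydrogenation (enolate 24, dienone 25) and reduction (26). This is why the spectator oxygen of ring B is placed at C2 and not at C3. A C2 ketone is flanked by quaternary C1 and enolises only toward C3. A C3 ketone would be β,γ-unsaturated to C5=C6, would enolise toward C4, and would leave C2 out of reach.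

23 to 18. The ring A diene comes from the C11 ketone of 18 by dehydrogenation (19, 20), dienyl triflate 21 and methyl cross-coupling (22). C20 is attached to an sp2 carbon so that C11 is decided later by oxygen delivery from the α face; methyl addition to the ketone would also come from the α face and give the wrong epimer.

18 to 15. The C9–O bond and H-10 come from the enone of 15 by nucleophilic epoxidation (16) and reductive opening (17).

15 to 14. This is the key disconnection. C5–C10 and C6–C9 are re-formed, so the ten-membered ring becomes ring B of a decalin carrying a bicyclo[2.2.0]hexane. The cut is made here because the medium ring then needs no ring-closing step.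

14 to 13 and 5. The two cyclobutane bonds C5–C6 and C9–C10 are cut by a [2+2] photocycloaddition. Cyclobutene 5 is symmetric, so there is no regiochemistry, and it brings the C7 and C8 oxygens.

13 to 6. C16 is put on by conjugate methylation and re-oxidation of 11 (through 12). C5=C10 comes from dehydration of ketol 9 to 10. C10–C11 and ring A come from a desymmetrising benzoin cyclisation of aldehyde 8, which sets C1. 8 comes from dione 6 through 7.

5 to 1. The cyclobutene is released by a retro-Diels–Alder reaction from 4, made from cyclooctatetraene 1 through 2 and 3.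

## Alternatives that were turned down

Alternative 1: The disconnection is C11–C12 inside ring A. A SmI2 pinacol coupling of a C11 methyl ketone with the C12 carbonyl of a Z enal closes ring A and gives cis-diol A1. In its favour, one step creates C11 and C12 with the cis relationship enforced by a samarium-bridged ketyl pair, and C13=C14 is already there. On ring A it is stronger than the chosen route, which leaves the 11,12-diol to a late osmylation. Against it, the enal also accepts an electron at its β carbon, so ketyl–olefin coupling and enal dimerisation compete, and the diol face relative to C15 rests on an acyclic conformation. More seriously, A1 holds only ring A. The ten-membered ring would still have to be closed between two neopentyl-type arms while C2–C9, five stereocentres and the Z olefin are built, so the hardest step is only postponed. The chosen strategy offers instead a medium ring that appears by bond cleavage from a rigid tricycle.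

Alternative 2: The disconnection is C1–C10 across a fourteen-membered cembranoid. Sc(OTf)3 opens a C1–C14 epoxide at C1, the E C10=C11 olefin attacks through C10 and water caps C11, giving A2. In its favour, it is biomimetic, and one operation forms both rings, quaternary C1, C10 and the C11 carbinol with the butenolide and the C2–C4 and C9 oxygens in place. In bonds formed per step it is stronger than the chosen key step, which forms no skeletal bond. Against it, the precursor is a fully functionalised macrocycle that needs its own long synthesis. The C1 cation can also eliminate, shift a hydride or be captured by C5=C6 or the butenolide, and the facial course at C10 and C11 depends on a macrocycle conformation that nothing fixes. A2 also still lacks the C12 oxygen, C13=C14 and the trans 8,17-diol. The chosen strategy accepts more later functionalisation in return for a ring-forming event whose course is set by strain.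

Alternative 3: The disconnections are C1–C15 and C9–C10 around ring A. A copper-catalysed asymmetric conjugate addition of a methylaluminium reagent sets C1, and the enolate, silylated in the same flask, adds to a three-carbon enal at C10 to give A3. In its favour, it is short and catalytic and sets C1, C10 and C9 at once; in its opening steps it is at least as reliable as steps 5–10 here. Against it, the aldol selectivity at C9 comes from an open transition state, C8 arrives as a vinyl CH, and the ten-membered ring again has to be closed by macrocyclisation with seven carbons missing. The chosen strategy delivers the medium ring, the Z olefin and the C7/C8 oxygens in steps 11 and 12 from a precursor of similar length.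

Key step: step 12

Remarks on the chemistry: briarane numbering is used for all intermediates (C15 on C1, C16 on C5, C17–C19 lactone, C20 on C11), and α is the face opposite the C15 methyl. The sense of induction of the triazolium salt in step 7 is assumed from the usual model; the enantiomeric salt is used if it proves opposite.

## Route

Step 1
Reactants: 1 cyclooctatetraene
Product: 2 dimethyl tricyclo[4.2.2.0(2,5)]deca-3,7,9-triene-7,8-dicarboxylate
Conditions: dimethyl acetylenedicarboxylate, o-xylene, 140 °C
Reagents that add atoms: dimethyl acetylenedicarboxylate, COC(=O)C#CC(=O)OC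
Why: Diels–Alder reaction of the bicyclo[4.2.0]octatriene valence tautomer of 1; the dienophile adds anti to the cyclobutene ring and leaves its olefin exposed.

Step 2
Reactants: 2 tricyclic triene diester
Product: 3 exo-cis-diol of 2
Conditions: OsO4 (1 mol %), N-methylmorpholine N-oxide, acetone–H2O, 0 °C to rt
Reagents that add atoms: osmium tetroxide, O=[Os](=O)(=O)=O; N-methylmorpholine N-oxide, C[N+]1([O-])CCOCC1; water, O
Why: Catalytic cis-dihydroxylation; the strained cyclobutene olefin should react ahead of the bicyclooctadiene olefin and the electron-poor diester olefin, and from its open exo face.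

Step 3
Reactants: 3 exo-cis-diol
Product: 4 acetonide of 3
Conditions: 2,2-dimethoxypropane, TsOH (cat.), acetone, rt
Reagents that add atoms: 2,2-dimethoxypropane, COC(C)(C)OC
Why: Acid-catalysed acetal exchange on a cis-1,2-diol.

Step 4
Reactants: 4 acetonide
Product: 5 cis-3,4-(isopropylidenedioxy)cyclobutene
Conditions: flash vacuum pyrolysis, 450 °C, 0.05 mbar
Reagents that add atoms: none
Why: Retro-Diels–Alder reaction driven by loss of an aromatic diester; the cis-fused dioxolane blocks conrotatory opening of the cyclobutene, so 5 should survive.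

Step 5
Reactants: 6 2-methylcyclohexane-1,3-dione
Product: 7 2-allyl-2-methylcyclohexane-1,3-dione
Conditions: allyl bromide, 1 M aq. NaOH, rt
Reagents that add atoms: allyl bromide, C=CCBr
Why: C-alkylation of the dione enolate with an allylic halide; it brings in C12–C14.

Step 6
Reactants: 7 allyl dione
Product: 8 4-(1-methyl-2,6-dioxocyclohexyl)butanal
Conditions: Rh(acac)(CO)2 (0.5 mol %), BiPhePhos, CO/H2 (1:1, 10 bar), toluene, 60 °C
Reagents that add atoms: carbon monoxide, [C-]#[O+]
Why: Linear-selective hydroformylation of a terminal olefin; it adds C11 as the aldehyde.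

Step 7
Reactants: 8 keto aldehyde
Product: 9 cis-fused ketol (C10 carbinol, C11 and C2 ketones, C1 S)
Conditions: aminoindanol-derived N-pentafluorophenyltriazolium tetrafluoroborate (10 mol %), Et3N (10 mol %), toluene, rt
Reagents that add atoms: none
Why: NHC-catalysed intramolecular crossed benzoin reaction; the Breslow intermediate at C11 adds to one of the two enantiotopic ring carbonyls, forming C10–C11 and ring A. The chiral carbene decides which carbonyl is attacked and so sets C1; the C10 carbinol centre is removed in step 8.

Step 8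
Reactants: 9 ketol
Product: 10 enone dione (C5=C10, C11 and C2 ketones)
Conditions: Burgess reagent, toluene, 70 °C
Reagents that add atoms: none
Why: syn-Dehydration of a tertiary α-ketol; only C5 carries a β-hydrogen, so the olefin can only form as C5=C10.

Step 9
Reactants: 10 enone dione
Product: 11 C2 ethylene ketal
Conditions: ethylene glycol, TsOH·H2O (cat.), benzene, reflux, Dean–Stark
Reagents that add atoms: ethylene glycol, OCCO
Why: Ketalisation; the saturated C2 carbonyl reacts ahead of the conjugated C11 carbonyl, as in Wieland–Miescher-type enediones.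

Step 10
Reactants: 11 ketal enone
Product: 13 tetrasubstituted enone (C16 on C5), via TMS enol ether 12 (not isolated)
Conditions: Me2CuLi, Me3SiCl, THF, −78 °C; then Pd(OAc)2, MeCN, rt
Reagents that add atoms: lithium dimethylcuprate, [Li+].C[Cu-]C
Why: Silyl-accelerated cuprate addition puts C16 on C5 and traps the C10=C11 enol ether; Saegusa–Ito oxidation restores C5=C10, the only position with a β-hydrogen.

Step 11
Reactants: 13 enone; 5 cyclobutene acetonide
Product: 14 cis-anti-cis photoadduct
Conditions: hν (medium-pressure Hg lamp, uranium-glass filter, λ > 330 nm), 5 (5 equiv), CH2Cl2, −40 °C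
Reagents that add atoms: none
Why: Triplet enone–alkene [2+2] photocycloaddition; the symmetric cyclobutene removes any regiochemical question. Addition should occur on the α face of C5/C10 (C15 is axial on the β face), with the four-membered ring turned away from ring B and the dioxolane exo; together these fix C7 and C8 as in 41.

Step 12
Reactants: 14 photoadduct
Product: 15 ten-membered dienone (Z C5=C6; C8 cis to C11 across C9=C10)
Conditions: degassed toluene, BHT (cat.), silylated sealed tube, 170 °C
Reagents that add atoms: none
Why: Heating homolyses a bond of the bicyclo[2.2.0]hexane to a cyclohexane-1,4-diyl, which cleaves the second bond, so that C6–C9 and C5–C10 are lost and C5=C6 and C9=C10 appear. The closest known reaction type is the thermal cycloreversion of cyclohexenone–cyclobutene [2+2] photoadducts to cyclodeca-1,5-dienes. The ten-membered ring is not closed by a bond-forming event: it is unveiled by fragmentation of the C5–C10 bond shared by ring B and the cyclobutane, while the C1–C4 tether holds the ends together. No stereocentre is created; C5, C6, C9 and C10 become trigonal and C1, C7 and C8 are untouched. The step needs the diyl to break C5–C10 and not C7–C8: C5–C10 joins two fully substituted carbons, one α to the C11 carbonyl, and its cleavage releases an enone, whereas C7–C8 cleavage would keep the vicinal quaternary centres and force the dioxolane into a nine-membered bis-enol ether. It also needs the right olefin geometry: the chair diyl with quaternary C1 equatorial puts C4 and C11 axial, which gives Z C5=C6 and places C8 cis to C11. A Cope rearrangement of 15 would rebuild the congested C5–C10 bond and break the enone conjugation, so it should not compete.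

Step 13
Reactants: 15 dienone
Product: 16 9,10-epoxy ketone
Conditions: t-BuOOH (anhydrous), DBU, CH2Cl2, 0 °C to rt
Reagents that add atoms: tert-butyl hydroperoxide, CC(C)(C)OO
Why: Weitz–Scheffer epoxidation of the strained enone; the isolated C5=C6 olefin is inert to the peroxide anion. A(1,3) strain holds H-8 in the enone plane, with C7 on one face and only the tied-back dioxolane oxygen on the other, so attack at C9 anti to C7 should give the C9 configuration of 41.

Step 14
Reactants: 16 epoxy ketone
Product: 17 β-hydroxy ketone (C9 OH, H-10 α)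
Conditions: SmI2 (2.5 equiv), THF–MeOH, −78 °C
Reagents that add atoms: none
Why: Reductive opening of an α,β-epoxy ketone at the Cα–O bond; the samarium enolate is protonated at C10 anti to the axial C15 methyl. This gives the trans ring fusion, which is also the more stable one (both ten-ring bonds equatorial on ring A).

Step 15
Reactants: 17 β-hydroxy ketone
Product: 18 C9 TBS ether
Conditions: t-BuMe2SiOTf, 2,6-lutidine, CH2Cl2, −78 °C
Reagents that add atoms: tert-butyldimethylsilyl triflate, CC(C)(C)[Si](C)(C)OS(=O)(=O)C(F)(F)F
Why: Silylation under non-basic conditions avoids retro-aldol cleavage and β-elimination.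

Step 16
Reactants: 18 ketone
Product: 20 C12=C13 enone, via lithium enolate 19 (not isolated)
Conditions: LiN(iPr)2, THF, −78 °C; then N-tert-butylbenzenesulfinimidoyl chloride, −78 °C
Reagents that add atoms: none
Why: Kinetic deprotonation at the C12 methylene (the C10 methine is flanked by C1 and C9), then one-pot sulfinimidoyl chloride dehydrogenation of the enolate.

Step 17
Reactants: 20 enone
Product: 21 dienyl triflate (C11(OTf)=C12, C13=C14)
Conditions: Tf2O, 2,6-di-tert-butyl-4-methylpyridine, CH2Cl2, 0 °C to rt
Reagents that add atoms: triflic anhydride, O=S(=O)(OS(=O)(=O)C(F)(F)F)C(F)(F)F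
Why: O-triflation of the enone and loss of the γ-hydrogen at C14 give the linear dienyl triflate, the thermodynamic outcome for cyclohexenones with a hindered pyridine base. No enolate is formed, so the C9 silyloxy group cannot be eliminated.

Step 18
Reactants: 21 dienyl triflate
Product: 22 ring A 1-methyl-1,3-diene
Conditions: Me2Zn, Pd(PPh3)4 (5 mol %), THF, 0 °C to rt
Reagents that add atoms: dimethylzinc, C[Zn]C
Why: Negishi coupling of an alkenyl triflate; it installs C20 on sp2 C11.

Step 19
Reactants: 22 diene ketal
Product: 23 C2 ketone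
Conditions: TsOH·H2O (cat.), acetone (2% H2O), rt
Reagents that add atoms: water, O
Why: Transketalisation to the solvent removes the C2 dioxolane; the 7,8-acetonide persists because acetone is the solvent.

Step 20
Reactants: 23 C2 ketone
Product: 25 (3Z,5Z)-dienone, via lithium enolate 24 (not isolated)
Conditions: LiN(iPr)2, THF, −78 °C; then N-tert-butylbenzenesulfinimidoyl chloride, −78 °C
Reagents that add atoms: none
Why: C2 is flanked by quaternary C1 and can enolise only toward C3, so the dehydrogenation is regiochemically fixed. The ring-cis C3=C4 olefin is the less strained geometry next to Z C5=C6 and is expected.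

Step 21
Reactants: 25 dienone
Product: 26 (2R)-dienol (C2 OH α)
Conditions: (S)-2-methyl-CBS-oxazaborolidine (1 equiv), catecholborane, toluene, −78 °C
Reagents that add atoms: none
Why: CBS reduction, 1,2-selective on the enone; with quaternary C1 as the large group and the alkenyl carbon as the small one, the (S)-catalyst should deliver hydride to give the 2R carbinol.

Step 22
Reactants: 26 dienol
Product: 27 C2, C9 bis-TBS ether
Conditions: t-BuMe2SiOTf, 2,6-lutidine, CH2Cl2, −78 to 0 °C
Reagents that add atoms: tert-butyldimethylsilyl triflate, CC(C)(C)[Si](C)(C)OS(=O)(=O)C(F)(F)F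
Why: Silylation of a hindered allylic alcohol so that the C8 oxidation and the aldol can be run.

Step 23
Reactants: 27 acetonide
Product: 28 7,8-diol
Conditions: AcOH–THF–H2O (3:1:1), 40 °C
Reagents that add atoms: none
Why: Mild hydrolysis of the allylic acetonide; secondary TBS ethers and the dienes should survive aqueous acetic acid.

Step 24
Reactants: 28 diol
Product: 29 C7 TES ether
Conditions: Et3SiCl, imidazole, CH2Cl2, −40 °C
Reagents that add atoms: chlorotriethylsilane, CC[Si](Cl)(CC)CC
Why: The allylic C7 hydroxyl is the less hindered one; the C8 hydroxyl is flanked by the C9 silyl ether.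

Step 25
Reactants: 29 C8 alcohol
Product: 30 C8 ketone
Conditions: Dess–Martin periodinane, NaHCO3, CH2Cl2, 0 °C to rt
Reagents that add atoms: none
Why: Buffered Dess–Martin oxidation keeps the epimerisable C7 and C9 centres away from base.

Step 26
Reactants: 31 (R)-lactic acid
Product: 32 (2R,5R)-2-tert-butyl-5-methyl-1,3-dioxolan-4-one
Conditions: pivalaldehyde, TsOH (cat.), pentane, reflux, Dean–Stark; crystallisation of the cis isomer
Reagents that add atoms: pivalaldehyde, CC(C)(C)C=O
Why: Acetalisation that stores the lactate configuration in the acetal carbon (self-regeneration of the stereocentre); the cis isomer is favoured.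

Step 27
Reactants: 30 C8 ketone; 32 dioxolanone
Product: 34 aldol adduct (C8–C17 bond), via lithium enolate 33 (not isolated)
Conditions: 32 (3 equiv), LiN(iPr)2, THF, −78 °C; CeCl3; then 30, −78 °C; H2O
Reagents that add atoms: none
Why: Aldol addition of the dioxolanone enolate, used as its weakly basic cerium enolate so that addition outruns proton transfer from C7. C17 is set by attack anti to the tert-butyl group (overall retention of the (R)-lactate centre). C8 should follow Felkin–Anh control from the bulky C9 silyloxy group, which places C17 anti to O7 as in 41, though the C7 silyloxy group argues the other way.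

Step 28
Reactants: 34 aldol adduct
Product: 36 γ-lactone (C2, C9 TBS), via C7 alcohol 35 (not isolated)
Conditions: HF·pyridine, pyridine, THF, 0 °C; then PPTS, CH2Cl2, rt
Reagents that add atoms: none
Why: The TES ether is cleaved selectively and the C7 hydroxyl opens the activated dioxolanone carbonyl (5-exo transacylation) with loss of pivalaldehyde, freeing the C17 hydroxyl. The C9 silyl ether blocks the alternative lactone.

Step 29
Reactants: 36 bis-TBS lactone
Product: 37 lactone with free C2 and C9 hydroxyls
Conditions: HF·pyridine (excess), THF, rt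
Reagents that add atoms: none
Why: Acidic fluoride removes both TBS ethers without the basic conditions that could trigger retro-aldol cleavage.

Step 30
Reactants: 37 dienol
Product: 38 3α,4α-epoxide
Conditions: VO(acac)2 (5 mol %), t-BuOOH, CH2Cl2, 0 °C
Reagents that add atoms: tert-butyl hydroperoxide, CC(C)(C)OO
Why: Vanadium-catalysed hydroxyl-directed epoxidation; it is syn-selective for cis-allylic alcohols in medium rings and takes the proximal olefin of a dienol. The C2 hydroxyl therefore sets C3 and the provisional C4 centre.

Step 31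
Reactants: 38 epoxy diol
Product: 39 C2, C9 diacetate
Conditions: Ac2O, pyridine, DMAP (cat.), CH2Cl2, 0 °C to rt
Reagents that add atoms: acetic anhydride, CC(=O)OC(C)=O
Why: Acetylation of the two secondary hydroxyls; the tertiary C8 and C17 hydroxyls should not react under these conditions.

Step 32
Reactants: 39 vinyl epoxide
Product: 40 2,4,9-triacetate with free C3 hydroxyl
Conditions: AcOH, NaOAc, 45 °C
Reagents that add atoms: acetic acid, CC(=O)O
Why: Acetolysis of the vinyl epoxide at the allylic carbon C4 with inversion gives the C4 β-acetate and leaves the C3 α-hydroxyl. The C2 acetate is cis to the epoxide and cannot take part.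

Step 33
Reactants: 40 ring A diene
Product: 41 target
Conditions: OsO4 (5 mol %), (DHQD)2PHAL (10 mol %), N-methylmorpholine N-oxide, acetone–H2O, 0 °C
Reagents that add atoms: osmium tetroxide, O=[Os](=O)(=O)=O; N-methylmorpholine N-oxide, C[N+]1([O-])CCOCC1; water, O
Why: Ligand-accelerated cis-dihydroxylation favours the trisubstituted C11=C12 olefin over cis-disubstituted C13=C14 and the acyloxy-flanked C5=C6. Attack on the α face, opposite the pseudoaxial C15 methyl, sets C11 and C12; the dihydroquinidine ligand is the one whose face preference matches this bias.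

## Compound list

1 | cyclooctatetraene | C1=CC=CC=CC=C1 | starting material
2 | dimethyl tricyclo[4.2.2.0(2,5)]deca-3,7,9-triene-7,8-dicarboxylate (meso; cyclobutene anti to the diester bridge) | COC(=O)C1=C(C(=O)OC)[C@@H]2C=C[C@H]1[C@H]1C=C[C@H]12 | intermediate
3 | exo-cis-3,4-diol of 2 (hydroxyls anti to the etheno bridge) | COC(=O)C1=C(C(=O)OC)[C@@H]2C=C[C@H]1[C@H]1[C@H](O)[C@H](O)[C@H]12 | intermediate
4 | acetonide of 3 | COC(=O)C1=C(C(=O)OC)[C@@H]2C=C[C@H]1[C@H]1[C@@H]3OC(C)(C)O[C@@H]3[C@H]12 | intermediate
5 | cis-3,4-(isopropylidenedioxy)cyclobutene, (1R,5S)-3,3-dimethyl-2,4-dioxabicyclo[3.2.0]hept-6-ene (meso) | CC1(C)O[C@@H]2C=C[C@@H]2O1 | intermediate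
6 | 2-methylcyclohexane-1,3-dione | CC1C(=O)CCCC1=O | starting material
7 | 2-allyl-2-methylcyclohexane-1,3-dione | C=CCC1(C)C(=O)CCCC1=O | intermediate
8 | 4-(1-methyl-2,6-dioxocyclohexyl)butanal | O=CCCCC1(C)C(=O)CCCC1=O | intermediate
9 | (4aS,8aR)-8a-hydroxy-4a-methyloctahydronaphthalene-1,5-dione (cis-fused ketol) | O=C1CCC[C@]2(O)C(=O)CCC[C@]12C | intermediate
10 | (4aS)-4a-methyl-2,3,4,4a,6,7-hexahydronaphthalene-1,5-dione (C5=C10 enone, C2 ketone) | O=C1CCC=C2C(=O)CCC[C@]12C | intermediate
11 | (4aS)-5,5-(ethylenedioxy)-4a-methyl-3,4,4a,5,6,7-hexahydronaphthalen-1(2H)-one | C13(OCCO3)CCC=C2C(=O)CCC[C@]12C | intermediate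
12 | trimethylsilyl enol ether of the 5α-methyl ketone (C10=C11 enol ether; not isolated) | C13(OCCO3)CC[C@H](C)C2=C(O[Si](C)(C)C)CCC[C@]12C | intermediate
13 | (4aS)-5,5-(ethylenedioxy)-4a,8-dimethyl-3,4,4a,5,6,7-hexahydronaphthalen-1(2H)-one | C13(OCCO3)CCC(C)=C2C(=O)CCC[C@]12C | intermediate
14 | cis-anti-cis photoadduct: cyclobutane C5–C6–C9–C10 on the α face of ring B, second cyclobutane C6–C7–C8–C9 anti to ring B, exo 7α,8α-acetonide, C2 ethylene ketal, C11 ketone | C13(OCCO3)CC[C@]4(C)[C@H]5[C@@H]6OC(C)(C)O[C@@H]6[C@H]5[C@@]42C(=O)CCC[C@]12C | intermediate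
15 | bicyclo[8.4.0] dienone: Z C5=C6, C9=C10 with C8 cis to C11, C11 ketone, 7α,8α-acetonide, C2 ethylene ketal | C13(OCCO3)CC/C(C)=C\[C@@H]4OC(C)(C)O[C@@H]4/C=C2\C(=O)CCC[C@]12C | intermediate
16 | 9,10-epoxy-11-ketone (epoxide oxygen on the face of O8) | C13(OCCO3)CC/C(C)=C\[C@@H]4OC(C)(C)O[C@@H]4[C@H]5O[C@@]52C(=O)CCC[C@]12C | intermediate
17 | 9β-hydroxy-11-ketone with H-10 α | C13(OCCO3)CC/C(C)=C\[C@@H]4OC(C)(C)O[C@@H]4[C@@H](O)[C@H]2C(=O)CCC[C@]12C | intermediate
18 | C9 tert-butyldimethylsilyl ether of 17 | C13(OCCO3)CC/C(C)=C\[C@@H]4OC(C)(C)O[C@@H]4[C@@H](O[Si](C)(C)C(C)(C)C)[C@H]2C(=O)CCC[C@]12C | intermediate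
19 | lithium C11(O)=C12 enolate of 18 (not isolated) | [Li+].C13(OCCO3)CC/C(C)=C\[C@@H]4OC(C)(C)O[C@@H]4[C@@H](O[Si](C)(C)C(C)(C)C)[C@H]2C([O-])=CCC[C@]12C | intermediate
20 | ring A enone (C11 ketone, C12=C13) | C13(OCCO3)CC/C(C)=C\[C@@H]4OC(C)(C)O[C@@H]4[C@@H](O[Si](C)(C)C(C)(C)C)[C@H]2C(=O)C=CC[C@]12C | intermediate
21 | ring A dienyl triflate (C11(OTf)=C12, C13=C14) | C13(OCCO3)CC/C(C)=C\[C@@H]4OC(C)(C)O[C@@H]4[C@@H](O[Si](C)(C)C(C)(C)C)[C@H]2C(OS(=O)(=O)C(F)(F)F)=CC=C[C@]12C | intermediate
22 | ring A 11-methyl-11,13-diene (C20 installed), C2 ketal | C13(OCCO3)CC/C(C)=C\[C@@H]4OC(C)(C)O[C@@H]4[C@@H](O[Si](C)(C)C(C)(C)C)[C@H]2C(C)=CC=C[C@]12C | intermediate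
23 | C2 ketone of 22 | O=C1CC/C(C)=C\[C@@H]4OC(C)(C)O[C@@H]4[C@@H](O[Si](C)(C)C(C)(C)C)[C@H]2C(C)=CC=C[C@]12C | intermediate
24 | lithium C2(O)=C3 enolate of 23 (not isolated) | [Li+].[O-]/C1=C/C/C(C)=C\[C@@H]4OC(C)(C)O[C@@H]4[C@@H](O[Si](C)(C)C(C)(C)C)[C@H]2C(C)=CC=C[C@]12C | intermediate
25 | (3Z,5Z)-dien-2-one | O=C1/C=C\C(C)=C/[C@@H]4OC(C)(C)O[C@@H]4[C@@H](O[Si](C)(C)C(C)(C)C)[C@H]2C(C)=CC=C[C@]12C | intermediate
26 | (2R)-dienol (C2 OH α) | O[C@@H]1/C=C\C(C)=C/[C@@H]4OC(C)(C)O[C@@H]4[C@@H](O[Si](C)(C)C(C)(C)C)[C@H]2C(C)=CC=C[C@]12C | intermediate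
27 | C2, C9 bis(tert-butyldimethylsilyl) ether, 7,8-acetonide | CC(C)(C)[Si](C)(C)O[C@@H]1/C=C\C(C)=C/[C@@H]4OC(C)(C)O[C@@H]4[C@@H](O[Si](C)(C)C(C)(C)C)[C@H]2C(C)=CC=C[C@]12C | intermediate
28 | 7α,8α-diol | CC(C)(C)[Si](C)(C)O[C@@H]1/C=C\C(C)=C/[C@H](O)[C@H](O)[C@@H](O[Si](C)(C)C(C)(C)C)[C@H]2C(C)=CC=C[C@]12C | intermediate
29 | C7 triethylsilyl ether, C8 alcohol | CC(C)(C)[Si](C)(C)O[C@@H]1/C=C\C(C)=C/[C@H](O[Si](CC)(CC)CC)[C@H](O)[C@@H](O[Si](C)(C)C(C)(C)C)[C@H]2C(C)=CC=C[C@]12C | intermediate
30 | C8 ketone | CC(C)(C)[Si](C)(C)O[C@@H]1/C=C\C(C)=C/[C@H](O[Si](CC)(CC)CC)C(=O)[C@@H](O[Si](C)(C)C(C)(C)C)[C@H]2C(C)=CC=C[C@]12C | intermediate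
31 | (R)-lactic acid | C[C@@H](O)C(=O)O | starting material
32 | (2R,5R)-2-tert-butyl-5-methyl-1,3-dioxolan-4-one (cis) | C[C@H]1O[C@@H](C(C)(C)C)OC1=O | intermediate
33 | lithium enolate of 32 (not isolated) | [Li+].CC1=C([O-])O[C@H](C(C)(C)C)O1 | intermediate
34 | aldol adduct: C8 tertiary alcohol (OH α) bearing the dioxolanone at C17 | CC(C)(C)[Si](C)(C)O[C@@H]1/C=C\C(C)=C/[C@H](O[Si](CC)(CC)CC)[C@@](O)([C@]5(C)O[C@@H](C(C)(C)C)OC5=O)[C@@H](O[Si](C)(C)C(C)(C)C)[C@H]2C(C)=CC=C[C@]12C | intermediate
35 | C7 alcohol of 34 (not isolated) | CC(C)(C)[Si](C)(C)O[C@@H]1/C=C\C(C)=C/[C@H](O)[C@@](O)([C@]5(C)O[C@@H](C(C)(C)C)OC5=O)[C@@H](O[Si](C)(C)C(C)(C)C)[C@H]2C(C)=CC=C[C@]12C | intermediate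
36 | γ-lactone with C8 and C17 hydroxyls, C2 and C9 TBS ethers | CC(C)(C)[Si](C)(C)O[C@@H]1/C=C\C(C)=C/[C@@H]5OC(=O)[C@@](C)(O)[C@@]5(O)[C@@H](O[Si](C)(C)C(C)(C)C)[C@H]2C(C)=CC=C[C@]12C | intermediate
37 | lactone tetraol (C2, C8, C9, C17 hydroxyls), dienol | O[C@@H]1/C=C\C(C)=C/[C@@H]5OC(=O)[C@@](C)(O)[C@@]5(O)[C@@H](O)[C@H]2C(C)=CC=C[C@]12C | intermediate
38 | 3α,4α-epoxide (syn to the C2 hydroxyl) | O[C@@H]1[C@@H]6O[C@@H]6/C(C)=C\[C@@H]5OC(=O)[C@@](C)(O)[C@@]5(O)[C@@H](O)[C@H]2C(C)=CC=C[C@]12C | intermediate
39 | C2, C9 diacetate of 38 | CC(=O)O[C@@H]1[C@@H]6O[C@@H]6/C(C)=C\[C@@H]5OC(=O)[C@@](C)(O)[C@@]5(O)[C@@H](OC(C)=O)[C@H]2C(C)=CC=C[C@]12C | intermediate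
40 | 2,4,9-triacetate with C3 hydroxyl and ring A 11,13-diene | CC(=O)O[C@@H]1[C@H](O)[C@@H](OC(C)=O)/C(C)=C\[C@@H]5OC(=O)[C@@](C)(O)[C@@]5(O)[C@@H](OC(C)=O)[C@H]2C(C)=CC=C[C@]12C | intermediate
41 | target | CC(=O)O[C@@H]1[C@H](O)[C@@H](OC(C)=O)/C(C)=C\[C@@H]2OC(=O)[C@@](C)(O)[C@@]2(O)[C@@H](OC(C)=O)[C@H]2[C@](C)(O)[C@H](O)C=C[C@]12C | target

## Step count and least certain steps

Total step count: 33. Longest linear sequence: 28 steps (steps 5–25 and 27–33, from 6). Steps 1–4 make 5 and step 26 makes 32.

Step 12 (key step). The diyl could fragment along C7–C8 or revert to 13 and 5, and the temperature needed could isomerise the ring-trans enone or start transannular reactions, because neither radical centre of the C6/C9 diyl is stabilised. Fallback: 14 is treated with SmI2–HMPA and t-BuOH (1 equiv) in THF at −78 °C. The C11 ketyl opens C5–C10, and the tertiary C5 radical opens the second cyclobutane at C6–C9. After a second electron transfer and protonation at C9, the ring-expanded samarium enolate is trapped with Me3SiCl as the trimethylsilyl enol ether of the ring-expanded 9,10-dihydro ketone F1. Saegusa–Ito oxidation of this enol ether with Pd(OAc)2 in MeCN reintroduces C9=C10 and returns to 15.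

Step 11. The cycloaddition may be slow, because the olefin is tetrasubstituted and the excited enone can lose its energy by γ-hydrogen transfer from C16. Addition on the β face or with the dioxolane endo would give C7 epimers. Fallback: 13 is irradiated with commercial cis-3,4-dichlorocyclobutene as cosolvent to give the dichloro photoadduct F2. Zinc dust in ethanol removes the vicinal chlorides to give the bicyclo[2.2.0]hexene F3. OsO4/N-methylmorpholine N-oxide dihydroxylates the strained olefin from its convex face to the exo-cis-7,8-diol F4, and 2,2-dimethoxypropane/TsOH returns to 14.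

Step 13. Facial selectivity at C9 may be poor if the reacting conformer of the ring-trans enone carries the C7 arm on the other face, which would give the C9 epimer. Fallback: 15 is subjected to copper-catalysed conjugate borylation (CuCl, NaOt-Bu, a Josiphos-type bisphosphine, bis(pinacolato)diboron, MeOH, THF) to give the C9 pinacol boronate F5, with the face set by the ligand. NaBO3·4H2O oxidises the C–B bond with retention and returns to 17.

Step 27. Proton transfer from C7 (α to the ketone and allylic to the diene) may outrun addition, and addition may take the wrong face of C8 because the Felkin preference of the C7 silyloxy group opposes that of C9. Fallback: 28 is acylated at the C7 hydroxyl with 2-bromopropanoyl bromide and pyridine to the C7 2-bromopropanoate F6. Dess–Martin oxidation gives the C8 ketone F7. SmI2 in THF at −78 °C forms the ester enolate without base and closes it onto C8 in an intramolecular Reformatsky reaction, giving the C17-unhydroxylated hydroxy lactone F8. Its dianion (KN(SiMe3)2, 2.2 equiv) is hydroxylated with 2-(phenylsulfonyl)-3-phenyloxaziridine and returns to 36. C17 would then rest on attack anti to the C8 alkoxide and would have to be verified.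

Step 32. Acetate could attack C6 with allylic transposition, or the epoxide could ionise with loss of configuration at C4, because the epoxide is allylic to C5=C6. Fallback: 39 is opened with water (0.05 M HClO4, THF–H2O, 0 °C) to the 2,9-diacetate 3α,4β-diol F9. The allylic, less hindered C4 hydroxyl is then acetylated selectively (AcCl, 2,4,6-collidine, CH2Cl2, −78 °C) and returns to 40.

## Further compounds

F1 | step 12 | trimethylsilyl enol ether (C10=C11) of the ring-expanded 9,10-dihydro ketone, Z C5=C6 | C13(OCCO3)CC/C(C)=C\[C@@H]4OC(C)(C)O[C@@H]4CC2=C(O[Si](C)(C)C)CCC[C@]12C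
F2 | step 11 | cis-anti-cis photoadduct of 13 with cis-3,4-dichlorocyclobutene (exo 7,8-dichloride) | C13(OCCO3)CC[C@]4(C)[C@H]5[C@H](Cl)[C@H](Cl)[C@H]5[C@@]42C(=O)CCC[C@]12C
F3 | step 11 | bicyclo[2.2.0]hex-2-ene (C7=C8) analogue of 14 | C13(OCCO3)CC[C@]4(C)[C@H]5C=C[C@H]5[C@@]42C(=O)CCC[C@]12C
F4 | step 11 | exo-cis-7,8-diol corresponding to 14 | C13(OCCO3)CC[C@]4(C)[C@H]5[C@H](O)[C@H](O)[C@H]5[C@@]42C(=O)CCC[C@]12C
F5 | step 13 | C9 pinacol boronate of the 9,10-dihydro ketone (H-10 α) | C13(OCCO3)CC/C(C)=C\[C@@H]4OC(C)(C)O[C@@H]4[C@@H](B5OC(C)(C)C(C)(C)O5)[C@H]2C(=O)CCC[C@]12C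
F6 | step 27 | C7 2-bromopropanoate of 28 (epimers at the bromide carbon) | CC(C)(C)[Si](C)(C)O[C@@H]1/C=C\C(C)=C/[C@H](OC(=O)C(C)Br)[C@H](O)[C@@H](O[Si](C)(C)C(C)(C)C)[C@H]2C(C)=CC=C[C@]12C
F7 | step 27 | C8 ketone of F6 | CC(C)(C)[Si](C)(C)O[C@@H]1/C=C\C(C)=C/[C@H](OC(=O)C(C)Br)C(=O)[C@@H](O[Si](C)(C)C(C)(C)C)[C@H]2C(C)=CC=C[C@]12C
F8 | step 27 | γ-lactone with C8 hydroxyl and C17 hydrogen (C17 epimers) | CC(C)(C)[Si](C)(C)O[C@@H]1/C=C\C(C)=C/[C@@H]5OC(=O)C(C)[C@@]5(O)[C@@H](O[Si](C)(C)C(C)(C)C)[C@H]2C(C)=CC=C[C@]12C
F9 | step 32 | 2,9-diacetate 3α,4β-diol | CC(=O)O[C@@H]1[C@H](O)[C@@H](O)/C(C)=C\[C@@H]5OC(=O)[C@@](C)(O)[C@@]5(O)[C@@H](OC(C)=O)[C@H]2C(C)=CC=C[C@]12C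
A1 | alternative 1 | 5-[(benzyloxy)methyl]-6-{[(4-methoxybenzyl)oxy]methyl}-1,5-dimethylcyclohex-3-ene-1,2-diol (ring A cis-diol) | COc1ccc(COC[C@H]2[C@](C)(O)[C@H](O)C=C[C@@]2(COCc2ccccc2)C)cc1
A2 | alternative 2 | bicyclo[8.4.0] butenolide with C11 and C14 hydroxyls, 2,4,9-tris(tert-butyldimethylsilyl) ethers and 3-methoxymethyl ether | CC(C)(C)[Si](C)(C)O[C@@H]1[C@H](OCOC)[C@@H](O[Si](C)(C)C(C)(C)C)/C(C)=C\[C@@H]2OC(=O)C(C)=C2[C@@H](O[Si](C)(C)C(C)(C)C)[C@H]2[C@](C)(O)CC[C@@H](O)[C@]12C
A3 | alternative 3 | 3-[(benzyloxy)methyl]-2-(1-hydroxyprop-2-en-1-yl)-3-methylcyclohexan-1-one | C=C[C@@H](O)[C@H]1C(=O)CCC[C@@]1(COCc1ccccc1)C
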